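**Retrosynthetic overview**
1. Broussonol A ⇐ removal of two MOM ethers ⇐ 5,7-bis-MOM flavonol ⇐ one-pot Claisen–Schmidt condensation / Algar–Flynn–Oyamada (AFO) oxidative cyclisation of an A-ring methyl ketone with a B-ring chromene aldehyde.
2. A-ring ketone ⇐ selective 4,6-bis-MOM protection ⇐ key step: direct Ir-catalysed C-(1,1-dimethylallyl)ation of C2v-symmetric 2,4,6-trihydroxyacetophenone through a dearomatised cyclohexadienone. It breaks the symmetry and sets the quaternary carbon in one step, with no O-prenyl ether and no sigmatropic shift.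
3. B-ring aldehyde ⇐ propargyl Claisen / 1,5-H shift / oxa-6π cascade ⇐ 4-O-(1,1-dimethylpropargyl) ether of 3,4-dihydroxybenzaldehyde.
4. Ring order: both benzene rings are bought; the 2H-pyran of the chromene closes first, the γ-pyranone C ring last.

Assumptions: the target has no stereocentre (it is achiral, so no stereocontrol is needed), and tert-butyl 2-methylbut-3-en-2-yl carbonate is bought as a catalogue reagent.

**Step 1**
Reactants: 1 1-(2,4,6-trihydroxyphenyl)ethan-1-one (phloroacetophenone); 2 tert-butyl 2-methylbut-3-en-2-yl carbonate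
Product: 4 1-[2,4,6-trihydroxy-3-(2-methylbut-3-en-2-yl)phenyl]ethan-1-one, via dearomatised dienone 3 (not isolated)
Conditions: 1 (2.0 equiv), 2 (1.0 equiv), [Ir(cod)Cl]2 (2.5 mol %), P(OPh)3 (10 mol %), Et3B (30 mol %), THF, 0 °C → rt
Reagents that add atoms: none
Why: Proposed new method: Ir(I)/phosphite ionises the tertiary allylic carbonate to a π-(1,1-dimethylallyl)iridium species that is attacked at its more substituted terminus by the soft ring carbon C3 (= C5 by symmetry) of the phloroacetophenone phenoxide (a vinylogous β-diketonate, freed by the tert-butoxide released on decarboxylation), giving dienone 3, which enolises to 4 with no stereocentre left; Et3B is added as a Lewis-acid co-catalyst expected to favour C- over O-attack, any aryl tert-allyl ether should re-ionise under the catalyst, and excess cheap 1 suppresses double alkylation; the closest known reaction types are Ir-catalysed branched-selective allylic alkylation of stabilised carbon nucleophiles that builds quaternary centres and Ir-catalysed dearomative reverse prenylation of indoles (Tsuji–Trost-type allylic alkylation).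

**Step 2**
Reactants: 4 1-[2,4,6-trihydroxy-3-(2-methylbut-3-en-2-yl)phenyl]ethan-1-one
Product: 5 1-[2-hydroxy-4,6-bis(methoxymethoxy)-3-(2-methylbut-3-en-2-yl)phenyl]ethan-1-one
Conditions: MOMCl (2.3 equiv), K2CO3 (3 equiv), acetone, 0 °C → 40 °C
Reagents that add atoms: chloromethyl methyl ether, COCCl
Why: Williamson-type MOM protection takes the para-OH and the less hindered ortho-OH, while the 2-OH, wedged between the hydrogen-bonding acetyl group and the tert-alkyl group, stays free, which fixes that this oxygen becomes O1 next to the reverse-prenyl group.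

**Step 3**
Reactants: 6 3,4-dihydroxybenzaldehyde; 7 3-chloro-3-methylbut-1-yne
Product: 8 3-hydroxy-4-[(2-methylbut-3-yn-2-yl)oxy]benzaldehyde
Conditions: 7 (1.3 equiv), K2CO3 (1.1 equiv), KI (10 mol %), CuI (5 mol %), DMF, 60 °C, N2
Reagents that add atoms: none
Why: Copper-catalysed propargylic etherification (Williamson type via a copper acetylide), in which one equivalent of weak base ionises and alkylates only the more acidic 4-OH para to the aldehyde.

**Step 4**
Reactants: 8 3-hydroxy-4-[(2-methylbut-3-yn-2-yl)oxy]benzaldehyde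
Product: 11 8-hydroxy-2,2-dimethyl-2H-chromene-6-carbaldehyde, via allenyl cyclohexadienone 9 (not isolated), via ortho-quinone methide 10 (not isolated)
Conditions: N,N-diethylaniline, 190 °C, 3 h, N2
Reagents that add atoms: none
Why: Aromatic propargyl Claisen rearrangement to the only free ortho carbon, then enolisation, 1,5-H shift and oxa-6π electrocyclisation, the standard thermal route to 2,2-dimethyl-2H-chromenes, leaving no stereocentre.

**Step 5**
Reactants: 5 1-[2-hydroxy-4,6-bis(methoxymethoxy)-3-(2-methylbut-3-en-2-yl)phenyl]ethan-1-one; 11 8-hydroxy-2,2-dimethyl-2H-chromene-6-carbaldehyde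
Product: 14 3-hydroxy-2-(8-hydroxy-2,2-dimethyl-2H-chromen-6-yl)-5,7-bis(methoxymethoxy)-8-(2-methylbut-3-en-2-yl)-4H-chromen-4-one, via chalcone 12 (not isolated), via trans-dihydroflavonol 13 (not isolated)
Conditions: KOH (50 % aq, 10 equiv), EtOH, rt, 36 h; then 30 % H2O2 (6 equiv), 0 °C → rt, 4 h; 1 M HCl work-up to pH 5
Reagents that add atoms: hydrogen peroxide, OO
Why: Claisen–Schmidt aldol condensation then Algar–Flynn–Oyamada oxidative cyclisation, in which the only free phenoxide (2'-O, next to the tert-alkyl group) closes 6-endo on the peroxide-activated enone whose β-carbon is activated by the para-oxygenated B ring, and excess alkaline H2O2 takes the trans-dihydroflavonol on to the flavonol, so the reverse-prenyl group ends at C8; the meta-phenoxide does not deactivate the aldehyde and alkaline H2O2 does not touch the isolated alkenes.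

**Step 6**
Reactants: 14 3-hydroxy-2-(8-hydroxy-2,2-dimethyl-2H-chromen-6-yl)-5,7-bis(methoxymethoxy)-8-(2-methylbut-3-en-2-yl)-4H-chromen-4-one
Product: 15 Broussonol A
Conditions: 3 M aq HCl/MeOH (1:10), 50 °C, 1–2 h
Reagents that add atoms: none
Why: Acid-catalysed acetal methanolysis (MOM removal) under mild conditions that spare the monosubstituted vinyl group (protonation would give only a secondary cation) and the chromene, and the achiral target has no stereocentre to scramble.

**Compound list**
1 | 1-(2,4,6-trihydroxyphenyl)ethan-1-one (phloroacetophenone) | CC(=O)c1c(O)cc(O)cc1O | starting material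
2 | tert-butyl 2-methylbut-3-en-2-yl carbonate | C=CC(C)(C)OC(=O)OC(C)(C)C | starting material
3 | 4-acetyl-3,5-dihydroxy-6-(2-methylbut-3-en-2-yl)cyclohexa-2,4-dien-1-one (racemic keto tautomer of 4) | CC(=O)C1=C(O)C(C(C)(C)C=C)C(=O)C=C1O | intermediate
4 | 1-[2,4,6-trihydroxy-3-(2-methylbut-3-en-2-yl)phenyl]ethan-1-one | CC(=O)c1c(O)cc(O)c(C(C)(C)C=C)c1O | intermediate
5 | 1-[2-hydroxy-4,6-bis(methoxymethoxy)-3-(2-methylbut-3-en-2-yl)phenyl]ethan-1-one | CC(=O)c1c(OCOC)cc(OCOC)c(C(C)(C)C=C)c1O | intermediate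
6 | 3,4-dihydroxybenzaldehyde | O=Cc1ccc(O)c(O)c1 | starting material
7 | 3-chloro-3-methylbut-1-yne | C#CC(C)(C)Cl | starting material
8 | 3-hydroxy-4-[(2-methylbut-3-yn-2-yl)oxy]benzaldehyde | O=Cc1ccc(OC(C)(C)C#C)c(O)c1 | intermediate
9 | 5-hydroxy-3-(3-methylbuta-1,2-dien-1-yl)-4-oxocyclohexa-1,5-diene-1-carbaldehyde (racemic) | O=CC1=CC(C=C=C(C)C)C(=O)C(O)=C1 | intermediate
10 | (3Z)-5-hydroxy-3-(3-methylbut-2-en-1-ylidene)-4-oxocyclohexa-1,5-diene-1-carbaldehyde | O=CC1=C/C(=C/C=C(C)C)C(=O)C(O)=C1 | intermediate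
11 | 8-hydroxy-2,2-dimethyl-2H-chromene-6-carbaldehyde | O=Cc1cc(O)c2c(c1)C=CC(C)(C)O2 | intermediate
12 | (E)-1-[2-hydroxy-4,6-bis(methoxymethoxy)-3-(2-methylbut-3-en-2-yl)phenyl]-3-(8-hydroxy-2,2-dimethyl-2H-chromen-6-yl)prop-2-en-1-one | O=C(/C=C/c1cc(O)c2c(c1)C=CC(C)(C)O2)c1c(OCOC)cc(OCOC)c(C(C)(C)C=C)c1O | intermediate
13 | trans-3-hydroxy-2-(8-hydroxy-2,2-dimethyl-2H-chromen-6-yl)-5,7-bis(methoxymethoxy)-8-(2-methylbut-3-en-2-yl)-2,3-dihydro-4H-chromen-4-one (racemic; 2R,3R enantiomer drawn) | O=C1c2c(OCOC)cc(OCOC)c(C(C)(C)C=C)c2O[C@H](c2cc(O)c3c(c2)C=CC(C)(C)O3)[C@H]1O | intermediate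
14 | 3-hydroxy-2-(8-hydroxy-2,2-dimethyl-2H-chromen-6-yl)-5,7-bis(methoxymethoxy)-8-(2-methylbut-3-en-2-yl)-4H-chromen-4-one | C=CC(C)(C)c1c(OCOC)cc(OCOC)c2c(=O)c(O)c(-c3cc(O)c4c(c3)C=CC(C)(C)O4)oc12 | intermediate
15 | Broussonol A, 3,5,7-trihydroxy-2-(8-hydroxy-2,2-dimethyl-2H-chromen-6-yl)-8-(2-methylbut-3-en-2-yl)-4H-chromen-4-one (achiral) | C=CC(C)(C)c1c(O)cc(O)c2c(=O)c(O)c(-c3cc(O)c4c(c3)C=CC(C)(C)O4)oc12 | target

**Totals**
Total step count: 6. Longest linear sequence: 4 (steps 1, 2, 5, 6).

**Steps most likely to fail, with fallbacks**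

Step 1 is the riskiest: it is a new method, and O-allylation, linear (normal prenyl) attack or double alkylation could dominate. The fallback sets out from 1. O-Prenylation of the most acidic 4-OH with prenyl bromide (K2CO3, acetone, rt) gives the still symmetric 1-[2,6-dihydroxy-4-[(3-methylbut-2-en-1-yl)oxy]phenyl]ethan-1-one F1. Its thermal aromatic Claisen rearrangement (N,N-diethylaniline, 190 °C) can only go to the two equivalent ortho carbons, passes through the same dienone 3 and comes back to the route at 4.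

Step 5 is second: the 6'-alkoxy group can divert the AFO reaction to the aurone, and the free B-ring phenol may slow the condensation. The fallback sets out from 5 and 11 and takes the flavonol oxygen from an enolate hydroxylation instead of the oxidative cyclisation. The condensation is stopped before the peroxide is added and chalcone 12 is isolated. NaOAc in refluxing EtOH closes it by oxa-Michael addition of the same 2'-oxygen to the racemic flavanone 2-(8-hydroxy-2,2-dimethyl-2H-chromen-6-yl)-5,7-bis(methoxymethoxy)-8-(2-methylbut-3-en-2-yl)-2,3-dihydro-4H-chromen-4-one F2. Its lithium enolate (LiHMDS, THF, −78 °C) is hydroxylated with 3-phenyl-2-(phenylsulfonyl)oxaziridine to the trans-dihydroflavonol 13, now isolated. Alkaline H2O2 (the second stage of the AFO reaction) then dehydrogenates it, and the sequence comes back to the route at 14.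

Step 6 is third: acid may cyclise the 7-OH onto the vinyl group or add methanol to the chromene. The fallback sets out from 4 and replaces the acid-labile MOM ethers by allyl ethers that come off under neutral conditions. Allyl bromide and K2CO3 in acetone give 1-[2-hydroxy-3-(2-methylbut-3-en-2-yl)-4,6-bis(prop-2-en-1-yloxy)phenyl]ethan-1-one F3, with the same selectivity as in step 2. The one-pot condensation/AFO sequence with 11 then runs through the bis-allyl chalcone F4 and the bis-allyl trans-dihydroflavonol F5 (neither isolated) to 3-hydroxy-2-(8-hydroxy-2,2-dimethyl-2H-chromen-6-yl)-8-(2-methylbut-3-en-2-yl)-5,7-bis(prop-2-en-1-yloxy)-4H-chromen-4-one F6. Pd(PPh3)4 (5 mol %) with excess morpholine in THF at rt transfers both O-allyl groups to the amine, and the sequence comes back to the route at 15.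

**Further compounds**
F1 | step 1 | 1-[2,6-dihydroxy-4-[(3-methylbut-2-en-1-yl)oxy]phenyl]ethan-1-one | CC(=O)c1c(O)cc(OCC=C(C)C)cc1O
F2 | step 5 | 2-(8-hydroxy-2,2-dimethyl-2H-chromen-6-yl)-5,7-bis(methoxymethoxy)-8-(2-methylbut-3-en-2-yl)-2,3-dihydro-4H-chromen-4-one (racemic) | O=C1CC(c2cc(O)c3c(c2)C=CC(C)(C)O3)Oc2c1c(OCOC)cc(OCOC)c2C(C)(C)C=C
F3 | step 6 | 1-[2-hydroxy-3-(2-methylbut-3-en-2-yl)-4,6-bis(prop-2-en-1-yloxy)phenyl]ethan-1-one | CC(=O)c1c(OCC=C)cc(OCC=C)c(C(C)(C)C=C)c1O
F4 | step 6 | (E)-1-[2-hydroxy-3-(2-methylbut-3-en-2-yl)-4,6-bis(prop-2-en-1-yloxy)phenyl]-3-(8-hydroxy-2,2-dimethyl-2H-chromen-6-yl)prop-2-en-1-one | O=C(/C=C/c1cc(O)c2c(c1)C=CC(C)(C)O2)c1c(OCC=C)cc(OCC=C)c(C(C)(C)C=C)c1O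
F5 | step 6 | trans-3-hydroxy-2-(8-hydroxy-2,2-dimethyl-2H-chromen-6-yl)-8-(2-methylbut-3-en-2-yl)-5,7-bis(prop-2-en-1-yloxy)-2,3-dihydro-4H-chromen-4-one (racemic; 2R,3R enantiomer drawn) | O=C1c2c(OCC=C)cc(OCC=C)c(C(C)(C)C=C)c2O[C@H](c2cc(O)c3c(c2)C=CC(C)(C)O3)[C@H]1O
F6 | step 6 | 3-hydroxy-2-(8-hydroxy-2,2-dimethyl-2H-chromen-6-yl)-8-(2-methylbut-3-en-2-yl)-5,7-bis(prop-2-en-1-yloxy)-4H-chromen-4-one | C=CC(C)(C)c1c(OCC=C)cc(OCC=C)c2c(=O)c(O)c(-c3cc(O)c4c(c3)C=CC(C)(C)O4)oc12
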